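The route rests on a [3+2] disconnection of the dihydrofuran ring across O1–C7a and C2–C3 (benzofuran numbering). The arene arrives as 5-acetyl-2-fluorobenzaldehyde; O1–C2 with the 1-(methoxycarbonyl)vinyl group arrives as a γ-silyloxy 2-(methoxycarbonyl)allylboronate. In one flask, a chiral-acid-catalysed allylboration joins C2 to the aldehyde carbon C3 and sets both stereocentres (syn, hence cis). Fluoride then unmasks O1, which displaces the fluoride at C7a. The step exploits two features: the C2 substituent is exactly the 2-carboxyallyl residue left by an allyl transfer, and C7a lies para to the C5 acetyl group, so the carbonyl that later becomes the ester-bearing carbinol activates the ring closure.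

Key step: step 3

Remark: the pinacol boronate 5 is taken as the commercial pinacol ester of 2-(methoxycarbonyl)ethylboronic acid. The two stages of step 3 run in one flask without isolation.

Step 1
Reactants: 1 5-bromo-2-fluorobenzaldehyde; 2 tributyl(1-ethoxyethenyl)stannane
Product: 4 5-acetyl-2-fluorobenzaldehyde, via enol ether 3 (not isolated)
Conditions: Pd(PPh3)4 (3 mol%), toluene, 100 °C; then 1 M HCl, THF, rt
Reagents that add atoms: water, O
Why: Stille coupling of the aryl bromide with the α-ethoxyvinylstannane (an acetyl anion equivalent) tolerates the aldehyde, and mild acid hydrolysis of the enol ether then releases the methyl ketone.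

Step 2
Reactants: 5 methyl 3-(4,4,5,5-tetramethyl-1,3,2-dioxaborolan-2-yl)propanoate; 6 methyl formate
Product: 8 methyl (2E)-3-[(tert-butyldimethylsilyl)oxy]-2-[(4,4,5,5-tetramethyl-1,3,2-dioxaborolan-2-yl)methyl]prop-2-enoate, via sodium enolate 7 (not isolated)
Conditions: NaH (1.2 equiv), MeOH (cat.), HCO2Me (3 equiv), THF, 0 °C to rt; then t-BuMe2SiCl (1.3 equiv), 0 °C to rt; the (E)-isomer is separated on Et3N-deactivated silica
Reagents that add atoms: tert-butyldimethylsilyl chloride, CC(C)(C)[Si](C)(C)Cl
Why: Crossed Claisen formylation of the ester is driven by deprotonation of the acidic α-formyl ester, and the hard silyl chloride then traps the enolate on oxygen; the (E)-geometry (silyloxy trans to the ester and cis to the CH2B group) should be the more stable one, as in β-alkoxy-α-alkylacrylates.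

Step 3
Reactants: 4 5-acetyl-2-fluorobenzaldehyde; 8 methyl (2E)-3-[(tert-butyldimethylsilyl)oxy]-2-[(4,4,5,5-tetramethyl-1,3,2-dioxaborolan-2-yl)methyl]prop-2-enoate
Product: 11 methyl 2-[(2S,3S)-5-acetyl-3-hydroxy-2,3-dihydro-1-benzofuran-2-yl]prop-2-enoate, via syn adduct 9 (not isolated), via cyclised borate 10 (not isolated)
Conditions: (R)-3,3'-bis(2,4,6-triisopropylphenyl)-1,1'-binaphthyl-2,2'-diyl hydrogen phosphate (5 mol%), 4 Å molecular sieves, toluene, −30 °C to 0 °C; then DMF, dried n-Bu4NF (3 equiv), 0 °C to rt; pH 7 phosphate buffer work-up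
Reagents that add atoms: none
Why: Proposed new method: in the first stage the chiral phosphoric acid hydrogen-bonds to a boronate oxygen and to the formyl C–H, and the γ-carbon of 8 adds to the aldehyde of 4 through a chair-like six-membered transition state (closest known type: Brønsted-acid-catalysed allyl- and crotylboration of aromatic aldehydes, a mode of activation also known for 2-alkoxycarbonylallylboronates), which forms C2–C3 and leaves O3 on boron in 9. In the second stage fluoride removes the silyl group from O1 and the alkoxide displaces the aryl fluoride at C7a by addition–elimination (closest known type: fluoride-mediated intramolecular SNAr etherification of silyl ethers onto activated fluoroarenes), which forms O1–C7a, and the expelled fluoride re-enters the cycle. The ring closes in the 5-exo-trig mode through a cyclohexadienyl anion whose charge is delocalised onto the para-acetyl group. C3 is controlled by the catalyst: the (R)-acid is expected to direct the allyl group to the Re face of the aldehyde, which gives 3S (the sense of induction is to be verified on the first run, and the (S)-acid is used if it is opposite). C2 is controlled by the alkene geometry of 8: the silyloxy group, cis to the CH2B group, sits axial in the chair and the aryl group equatorial, which gives the syn adduct and therefore the cis-2,3 ring. The step needs aldehyde-over-ketone chemoselectivity (inherent to allylboration), O1-over-O3 selectivity and suppression of lactonisation onto the methyl ester; only O1 can reach C7a in a five-membered ring, and O3 should stay bound to boron as a fluoroborate until the buffered work-up.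

Step 4
Reactants: 11 methyl 2-[(2S,3S)-5-acetyl-3-hydroxy-2,3-dihydro-1-benzofuran-2-yl]prop-2-enoate
Product: 12 methyl 2-[(2S,3S)-5-acetyl-3-(acetyloxy)-2,3-dihydro-1-benzofuran-2-yl]prop-2-enoate
Conditions: Ac2O (1.5 equiv), pyridine, 4-(dimethylamino)pyridine (5 mol%), CH2Cl2, 0 °C, on the crude alcohol
Reagents that add atoms: acetic anhydride, CC(=O)OC(C)=O
Why: Nucleophile-catalysed O-acylation of the secondary benzylic alcohol is fast at 0 °C, which should forestall lactonisation of the cis hydroxy ester, and no stereocentre is touched.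

Step 5
Reactants: 12 methyl 2-[(2S,3S)-5-acetyl-3-(acetyloxy)-2,3-dihydro-1-benzofuran-2-yl]prop-2-enoate
Product: 13 methyl 2-[(2S,3S)-3-(acetyloxy)-5-[(1S)-1-hydroxyethyl]-2,3-dihydro-1-benzofuran-2-yl]prop-2-enoate
Conditions: (3aR)-1-methyl-3,3-diphenyltetrahydro-1H,3H-pyrrolo[1,2-c][1,3,2]oxazaborole (20 mol%), catecholborane (1.5 equiv), toluene, −78 °C; MeOH quench, aq. NaHCO3 wash
Reagents that add atoms: none
Why: Corey–Bakshi–Shibata reduction, in which the (R)-oxazaborolidine binds the aryl methyl ketone with the aryl group in the large-group position and delivers hydride to give the (S)-carbinol; catecholborane at −78 °C should leave the acrylate, both esters and the allylic aryl ether untouched.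

Step 6
Reactants: 13 methyl 2-[(2S,3S)-3-(acetyloxy)-5-[(1S)-1-hydroxyethyl]-2,3-dihydro-1-benzofuran-2-yl]prop-2-enoate; 14 angelic acid [(2Z)-2-methylbut-2-enoic acid]
Product: 16 methyl 2-[(2S,3S)-3-(acetyloxy)-5-[(1S)-1-{[(2Z)-2-methylbut-2-enoyl]oxy}ethyl]-2,3-dihydro-1-benzofuran-2-yl]prop-2-enoate, via mixed anhydride 15 (not isolated)
Conditions: 14 (3 equiv), 2,4,6-trichlorobenzoyl chloride (3 equiv), Et3N (3.3 equiv), toluene, rt; then 13, toluene, 70 °C, no pyridine-type catalyst
Reagents that add atoms: none
Why: Yamaguchi esterification through the mixed trichlorobenzoic anhydride, run without a nucleophilic catalyst so that the (Z)-alkene should not isomerise to the tiglate by addition–elimination; the carbinol C–O bond is not broken, so its (S)-configuration is retained.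

Compound list
1 | 5-bromo-2-fluorobenzaldehyde | O=Cc1cc(Br)ccc1F | starting material
2 | tributyl(1-ethoxyethenyl)stannane | CCCC[Sn](CCCC)(CCCC)C(=C)OCC | starting material
3 | 5-(1-ethoxyethenyl)-2-fluorobenzaldehyde | C=C(OCC)c1ccc(F)c(C=O)c1 | intermediate
4 | 5-acetyl-2-fluorobenzaldehyde | CC(=O)c1ccc(F)c(C=O)c1 | intermediate
5 | methyl 3-(4,4,5,5-tetramethyl-1,3,2-dioxaborolan-2-yl)propanoate | COC(=O)CCB1OC(C)(C)C(C)(C)O1 | starting material
6 | methyl formate | COC=O | starting material
7 | sodium 3-methoxy-3-oxo-2-[(4,4,5,5-tetramethyl-1,3,2-dioxaborolan-2-yl)methyl]prop-1-en-1-olate | [Na+].[O-]C=C(CB1OC(C)(C)C(C)(C)O1)C(=O)OC | intermediate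
8 | methyl (2E)-3-[(tert-butyldimethylsilyl)oxy]-2-[(4,4,5,5-tetramethyl-1,3,2-dioxaborolan-2-yl)methyl]prop-2-enoate | COC(=O)/C(CB1OC(C)(C)C(C)(C)O1)=C/O[Si](C)(C)C(C)(C)C | intermediate
9 | methyl (3S,4S)-4-(5-acetyl-2-fluorophenyl)-3-[(tert-butyldimethylsilyl)oxy]-2-methylidene-4-[(4,4,5,5-tetramethyl-1,3,2-dioxaborolan-2-yl)oxy]butanoate | C=C(C(=O)OC)[C@H](O[Si](C)(C)C(C)(C)C)[C@@H](OB1OC(C)(C)C(C)(C)O1)c1cc(C(C)=O)ccc1F | intermediate
10 | methyl 2-[(2S,3S)-5-acetyl-3-[(4,4,5,5-tetramethyl-1,3,2-dioxaborolan-2-yl)oxy]-2,3-dihydro-1-benzofuran-2-yl]prop-2-enoate | C=C(C(=O)OC)[C@@H]1Oc2ccc(C(C)=O)cc2[C@@H]1OB1OC(C)(C)C(C)(C)O1 | intermediate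
11 | methyl 2-[(2S,3S)-5-acetyl-3-hydroxy-2,3-dihydro-1-benzofuran-2-yl]prop-2-enoate | C=C(C(=O)OC)[C@@H]1Oc2ccc(C(C)=O)cc2[C@@H]1O | intermediate
12 | methyl 2-[(2S,3S)-5-acetyl-3-(acetyloxy)-2,3-dihydro-1-benzofuran-2-yl]prop-2-enoate | C=C(C(=O)OC)[C@@H]1Oc2ccc(C(C)=O)cc2[C@@H]1OC(C)=O | intermediate
13 | methyl 2-[(2S,3S)-3-(acetyloxy)-5-[(1S)-1-hydroxyethyl]-2,3-dihydro-1-benzofuran-2-yl]prop-2-enoate | C=C(C(=O)OC)[C@@H]1Oc2ccc([C@H](C)O)cc2[C@@H]1OC(C)=O | intermediate
14 | angelic acid, (2Z)-2-methylbut-2-enoic acid | C/C=C(/C)C(=O)O | starting material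
15 | (2Z)-2-methylbut-2-enoic 2,4,6-trichlorobenzoic anhydride | C/C=C(/C)C(=O)OC(=O)c1c(Cl)cc(Cl)cc1Cl | intermediate
16 | methyl 2-[(2S,3S)-3-(acetyloxy)-5-[(1S)-1-{[(2Z)-2-methylbut-2-enoyl]oxy}ethyl]-2,3-dihydro-1-benzofuran-2-yl]prop-2-enoate | C=C(C(=O)OC)[C@@H]1Oc2ccc([C@H](C)OC(=O)/C(C)=C\C)cc2[C@@H]1OC(C)=O | target

Total step count: 6
Longest linear sequence: 5 steps (steps 1, 3, 4, 5 and 6 from 1; equally steps 2 to 6 from 5)

Steps most likely to fail

Step 3. The allyl transfer from the electron-poor boronate may be slow or poorly face-selective, and in the fluoride stage lactonisation of the C3 oxygen onto the methyl ester may compete with ring closure. The fallback makes the two bonds separately by known reactions and sets out from 4. SNAr with methyl 2-(hydroxymethyl)prop-2-enoate (K2CO3, DMF, rt) should give the aryl ether methyl 2-[(4-acetyl-2-formylphenoxy)methyl]prop-2-enoate F1. Irradiation (350 nm, benzene) should bring about δ-hydrogen abstraction by the excited aldehyde from the doubly activated OCH2 group and Yang cyclisation of the 1,5-biradical to the 3-hydroxy-2,3-dihydrobenzofuran, from which the racemic cis alcohol F2 is separated from the trans isomer. Lipase-catalysed acylation (immobilised Candida antarctica lipase B, vinyl acetate, tert-butyl methyl ether) is expected to acetylate the (2S,3S)-enantiomer, whose C3 has the spatial arrangement of the fast-reacting enantiomer of 1-indanol. This returns to the route at 12 and leaves the (2R,3R)-alcohol F3.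

Step 2. The alkoxide may attack boron or the ester may self-condense during the formylation, and the enol ether may form with the wrong geometry. The fallback avoids alkoxide and hydride bases and sets out from 5. Heating with tert-butoxybis(dimethylamino)methane (neat, 90 °C) should give the enamino ester methyl (2E)-3-(dimethylamino)-2-[(4,4,5,5-tetramethyl-1,3,2-dioxaborolan-2-yl)methyl]prop-2-enoate F4. Hydrolysis (1 M HCl, THF, 0 °C) should give the formyl ester methyl 2-formyl-3-(4,4,5,5-tetramethyl-1,3,2-dioxaborolan-2-yl)propanoate F5, largely as its enol. Silylation under equilibrating conditions (t-BuMe2SiCl, Et3N, CH2Cl2) returns to the route at 8.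

Step 6. The angeloyl unit may isomerise from Z to E during acyl activation, and the para-alkoxy benzylic carbinol may ionise at 70 °C. The fallback builds the (Z)-alkene on an ester that is already in place and sets out from 13. Acylation with 2-[bis(2,2,2-trifluoroethoxy)phosphoryl]propanoic acid (N,N'-dicyclohexylcarbodiimide, 4-(dimethylamino)pyridine cat., CH2Cl2, 0 °C) should give the phosphonate ester methyl 2-[(2S,3S)-3-(acetyloxy)-5-[(1S)-1-({2-[bis(2,2,2-trifluoroethoxy)phosphoryl]propanoyl}oxy)ethyl]-2,3-dihydro-1-benzofuran-2-yl]prop-2-enoate F6. A Still–Gennari olefination with acetaldehyde (KN(SiMe3)2, 18-crown-6, THF, −78 °C) should then give the (Z)-2-methylbut-2-enoate and returns to the route at 16.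

Further compounds
F1 | step 3 | methyl 2-[(4-acetyl-2-formylphenoxy)methyl]prop-2-enoate | C=C(COc1ccc(C(C)=O)cc1C=O)C(=O)OC
F2 | step 3 | racemic cis-methyl 2-(5-acetyl-3-hydroxy-2,3-dihydro-1-benzofuran-2-yl)prop-2-enoate (both enantiomers) | C=C(C(=O)OC)[C@@H]1Oc2ccc(C(C)=O)cc2[C@@H]1O.C=C(C(=O)OC)[C@H]1Oc2ccc(C(C)=O)cc2[C@H]1O
F3 | step 3 | methyl 2-[(2R,3R)-5-acetyl-3-hydroxy-2,3-dihydro-1-benzofuran-2-yl]prop-2-enoate | C=C(C(=O)OC)[C@H]1Oc2ccc(C(C)=O)cc2[C@H]1O
F4 | step 2 | methyl (2E)-3-(dimethylamino)-2-[(4,4,5,5-tetramethyl-1,3,2-dioxaborolan-2-yl)methyl]prop-2-enoate | COC(=O)/C(CB1OC(C)(C)C(C)(C)O1)=C/N(C)C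
F5 | step 2 | methyl 2-formyl-3-(4,4,5,5-tetramethyl-1,3,2-dioxaborolan-2-yl)propanoate | COC(=O)C(C=O)CB1OC(C)(C)C(C)(C)O1
F6 | step 6 | methyl 2-[(2S,3S)-3-(acetyloxy)-5-[(1S)-1-({2-[bis(2,2,2-trifluoroethoxy)phosphoryl]propanoyl}oxy)ethyl]-2,3-dihydro-1-benzofuran-2-yl]prop-2-enoate | C=C(C(=O)OC)[C@@H]1Oc2ccc([C@H](C)OC(=O)C(C)P(=O)(OCC(F)(F)F)OCC(F)(F)F)cc2[C@@H]1OC(C)=O
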